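**Plan**

- Retrosynthesis: first cut the C5=C6 olefin of ring B (ring-closing metathesis). Then cut the C(sp3)–C(sp2) bond between the ethylene linker and C-2 of ring A (B-alkyl Suzuki coupling at the tetrasubstituted enol-triflate carbon). This leaves fragment 1 (a vinyl-substituted 1,2-dioxane ester) and fragment 2 (a ring A enol triflate with cis vinyl and 3-methylbut-3-enyl arms).
- Forward order of rings: the 1,2-dioxane in fragment 1 (intramolecular SN2 of a tertiary hydroperoxide); ring A in fragment 2 (double Michael annulation on a butenolide, whose lactone is a temporary ring that enforces the cis arms); union of the fragments; ring B last.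
- Enabling feature: ring B (C4a, C5, C6, C7, C8, C8a; naphthalene numbering) carries one functional group, the trisubstituted C5=C6 bond, with C5 on ring-fusion carbon C4a and C6 two CH2 groups from C8a. The cis fusion puts both arms on one face of ring A, and the only other olefin (C2=C3) is tetrasubstituted and inert to metathesis.
- Stereochemistry: C4a/C8a are relayed from the single acetal stereocentre of the purchased (5R)-menthyloxybutenolide (anti addition, then cis ring closure). C-2 of the propanoate and C-3 of the dioxane come from a (Z)-crotylboration (reagent control), with inversion at C-3 on ring closure. C-6 of the dioxane comes from a Shi epoxidation, with inversion on perhydrolysis.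

Key step: step 17

**Route**

Step 1
Reactants: 1 3-methylbut-3-en-2-ol (racemic); 2 ethyl vinyl ether
Product: 4 (4E)-4-methylhex-4-enal, via allyl vinyl ether 3 (not isolated)
Conditions: Hg(OAc)2 (5 mol %), 2 as solvent, reflux; evaporate; then neat, 140 °C, sealed tube
Reagents that add atoms: none
Why: Claisen rearrangement: mercury-catalysed vinyl transfer to the allylic alcohol followed by a [3,3]-sigmatropic shift through a chair with the carbinol methyl equatorial should deliver the (E)-trisubstituted olefin, and the stereocentre of racemic 1 is destroyed in the process.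

Step 2
Reactants: 4 (4E)-4-methylhex-4-enal
Product: 5 (3S,4S,7E)-3,7-dimethylnona-1,7-dien-4-ol
Conditions: cis-but-2-ene, KOt-Bu, n-BuLi, THF, −78 to −45 °C; (+)-Ipc2BOMe [from (−)-α-pinene], −78 °C; BF3·OEt2; then 4, −78 °C; NaOH, H2O2, 0 °C to rt
Reagents that add atoms: B-[(Z)-but-2-en-1-yl]diisopinocampheylborane (made in the flask), C/C=C\CB([C@H]1C[C@H]2C[C@H](C2(C)C)[C@@H]1C)[C@H]1C[C@H]2C[C@H](C2(C)C)[C@@H]1C
Why: Brown (Z)-crotylboration through a closed chair transition state should give the syn C3/C4 pair from the Z-olefin, while the isopinocampheyl groups derived from (−)-α-pinene direct attack to the Re face of the aldehyde and set (4S), hence (3S,4S).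

Step 3
Reactants: 5 (3S,4S,7E)-3,7-dimethylnona-1,7-dien-4-ol
Product: 6 (3S,4S,7E)-3,7-dimethylnona-1,7-dien-4-yl methanesulfonate
Conditions: MsCl, Et3N, CH2Cl2, 0 °C
Reagents that add atoms: methanesulfonyl chloride, CS(=O)(=O)Cl
Why: Sulfonylation of the secondary alcohol with retention turns C-4 into the electrophile for the later inverting ring closure; no stereocentre is altered.

Step 4
Reactants: 6 (3S,4S,7E)-3,7-dimethylnona-1,7-dien-4-yl methanesulfonate
Product: 7 (3S,4S)-6-[(2R,3R)-2,3-dimethyloxiran-2-yl]-3-methylhex-1-en-4-yl methanesulfonate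
Conditions: D-fructose-derived Shi ketone (30 mol %), KHSO5 (as 2KHSO5·KHSO4·K2SO4), K2CO3, Bu4NHSO4, MeCN/dimethoxymethane/aq. Na2B4O7–Na2EDTA buffer, 0 °C
Reagents that add atoms: potassium peroxymonosulfate, [K+].[O-]S(=O)(=O)OO
Why: Shi asymmetric epoxidation: the chiral dioxirane reacts through a spiro transition state with the electron-rich trisubstituted (E)-olefin in preference to the monosubstituted vinyl group and should set the (2R,3R)-epoxide under reagent control.

Step 5
Reactants: 7 (3S,4S)-6-[(2R,3R)-2,3-dimethyloxiran-2-yl]-3-methylhex-1-en-4-yl methanesulfonate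
Product: 8 (3S,4S,7S,8R)-7-hydroperoxy-8-hydroxy-3,7-dimethylnon-1-en-4-yl methanesulfonate
Conditions: H2O2 (anhydrous ethereal solution, excess), H3PMo12O40 (5 mol %), Et2O, rt
Reagents that add atoms: hydrogen peroxide, OO
Why: Acid-catalysed perhydrolysis of a trisubstituted epoxide: hydrogen peroxide opens the activated oxirane at the tertiary carbon with inversion, fixing the quaternary peroxy centre as (7S) while C-8 keeps its oxygen.

Step 6
Reactants: 8 (3S,4S,7S,8R)-7-hydroperoxy-8-hydroxy-3,7-dimethylnon-1-en-4-yl methanesulfonate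
Product: 9 (1R)-1-[(3S,6R)-6-[(2S)-but-3-en-2-yl]-3-methyl-1,2-dioxan-3-yl]ethan-1-ol
Conditions: KOt-Bu (1.05 equiv), 18-crown-6, THF, 0 °C to rt
Reagents that add atoms: none
Why: Intramolecular alkylation of a hydroperoxide (6-exo-tet SN2): the peroxy anion, far more acidic than the alcohol, displaces the secondary mesylate with inversion and so sets the ring CH–O centre (R) of the 1,2-dioxane.

Step 7
Reactants: 9 (1R)-1-[(3S,6R)-6-[(2S)-but-3-en-2-yl]-3-methyl-1,2-dioxan-3-yl]ethan-1-ol
Product: 11 (2R)-2-[(3R,6S)-6-[(1R)-1-hydroxyethyl]-6-methyl-1,2-dioxan-3-yl]propanoic acid, via dioxanylpropanal 10 (not isolated)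
Conditions: O3, CH2Cl2/MeOH, −78 °C; Me2S; evaporate; then NaClO2, NaH2PO4, 2-methylbut-2-ene, t-BuOH/H2O, 0 °C to rt
Reagents that add atoms: ozone, [O-][O+]=O; sodium chlorite, [Na+].[O-]Cl=O
Why: Ozonolysis followed by Pinnick oxidation converts the remaining vinyl group into the carboxylic acid without touching the dialkyl peroxide or the secondary alcohol, and the α-methyl stereocentre is kept because the aldehyde is oxidised at once under buffered conditions.

Step 8
Reactants: 11 (2R)-2-[(3R,6S)-6-[(1R)-1-hydroxyethyl]-6-methyl-1,2-dioxan-3-yl]propanoic acid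
Product: 12 methyl (2R)-2-[(3R,6S)-6-[(1R)-1-hydroxyethyl]-6-methyl-1,2-dioxan-3-yl]propanoate
Conditions: Me3SiCHN2, toluene/MeOH (4:1), 0 °C
Reagents that add atoms: trimethylsilyldiazomethane, C[Si](C)(C)C=[N+]=[N-]
Why: Esterification with trimethylsilyldiazomethane methylates only the carboxylic acid under neutral conditions that leave the peroxide and the alcohol alone.

Step 9
Reactants: 12 methyl (2R)-2-[(3R,6S)-6-[(1R)-1-hydroxyethyl]-6-methyl-1,2-dioxan-3-yl]propanoate
Product: 13 methyl (2R)-2-[(3R,6S)-6-ethenyl-6-methyl-1,2-dioxan-3-yl]propanoate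
Conditions: Burgess reagent (MeO2CN−SO2N+Et3), benzene, 50 °C
Reagents that add atoms: none
Why: Burgess dehydration (syn-elimination of the sulfamate ester): only the methyl group offers β-hydrogens, the other neighbour being quaternary, so the terminal vinyl group should form regiospecifically under neutral conditions that the peroxide tolerates.

Step 10
Reactants: 14 2-methylpentan-3-one
Product: 15 2,4-dimethylpent-1-en-3-one
Conditions: paraformaldehyde, i-Pr2NH·CF3CO2H (1 equiv), CF3CO2H (10 mol %), THF, reflux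
Reagents that add atoms: formaldehyde (as paraformaldehyde), C=O
Why: α-Methylenation (Mannich-type condensation and elimination): only the CH2 of the ethyl group can give the enone, the isopropyl methine having a single α-hydrogen.

Step 11
Reactants: 15 2,4-dimethylpent-1-en-3-one; 16 (5R)-5-{[(1R,2S,5R)-5-methyl-2-(propan-2-yl)cyclohexyl]oxy}furan-2(5H)-one
Product: 20 (3R,3aS,7aS)-4,4,6-trimethyl-3-{[(1R,2S,5R)-5-methyl-2-(propan-2-yl)cyclohexyl]oxy}-1-oxo-1,3,3a,4,7,7a-hexahydro-2-benzofuran-5-yl trifluoromethanesulfonate, via lithium dienolate 17 (not isolated), via lithium lactone enolate 18 (not isolated), via bicyclic lithium enolate 19 (not isolated)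
Conditions: LDA (1.05 equiv), THF, −78 °C, slow addition of 15; 16, −78 to −20 °C; then N-(5-chloropyridin-2-yl)bis(trifluoromethanesulfonimide), −78 to 0 °C
Reagents that add atoms: N-(5-chloropyridin-2-yl)bis(trifluoromethanesulfonimide) (Comins' reagent), FC(F)(F)S(=O)(=O)N(c1ccc(Cl)cn1)S(=O)(=O)C(F)(F)F
Why: Anionic double Michael annulation (formal [4+2]) with enolate O-triflation: the fully substituted α′-carbon of the cross-conjugated dienolate adds to C-4 of the butenolide anti to the menthyloxy group (sets C-3a), the lactone enolate then closes the six-membered ring by 6-endo Michael addition on the same face to give the cis fusion (sets C-7a), and the regiodefined tetrasubstituted enolate is trapped as the triflate.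

Step 12
Reactants: 20 (3R,3aS,7aS)-menthyloxy lactone enol triflate
Product: 22 (3aS,7aS)-4,4,6-trimethyl-1-oxo-1,3,3a,4,7,7a-hexahydro-2-benzofuran-5-yl trifluoromethanesulfonate, via pseudo-acid 21 (not isolated)
Conditions: CF3CO2H/H2O (4:1), 40 °C; evaporate; NaBH4, THF/EtOH, 0 °C; then 1 M HCl, rt
Reagents that add atoms: water, O
Why: Acetal hydrolysis, borohydride reduction and lactonisation: the menthyl auxiliary is released, the liberated aldehyde (pseudo-acid form) is reduced to the primary alcohol and closes onto the acid, so the acetal carbon becomes the lactone CH2 while the enol triflate and both ring-fusion centres are unaffected.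

Step 13
Reactants: 22 (3aS,7aS)-4,4,6-trimethyl-1-oxo-1,3,3a,4,7,7a-hexahydro-2-benzofuran-5-yl trifluoromethanesulfonate
Product: 23 (3aS,7aS)-1-hydroxy-4,4,6-trimethyl-1,3,3a,4,7,7a-hexahydro-2-benzofuran-5-yl trifluoromethanesulfonate (anomeric mixture)
Conditions: i-Bu2AlH (1.1 equiv), CH2Cl2, −78 °C; Rochelle-salt work-up
Reagents that add atoms: none
Why: Partial reduction of the lactone with one equivalent of hydride at low temperature stops at the lactol, the enol triflate being inert to the aluminium hydride under these conditions.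

Step 14
Reactants: 23 (3aS,7aS)-lactol enol triflate
Product: 24 (4R,5S)-4-ethenyl-5-(hydroxymethyl)-2,6,6-trimethylcyclohex-1-en-1-yl trifluoromethanesulfonate
Conditions: Ph3PCH3Br, KOt-Bu, THF, 0 °C; then 23, −78 to 0 °C
Reagents that add atoms: methylidenetriphenylphosphorane (made in the flask), C=P(c1ccccc1)(c1ccccc1)c1ccccc1
Why: Wittig methylenation of the open hydroxy-aldehyde form of the lactol installs the vinyl group on C-4 and frees the hydroxymethyl group on C-5, the cis relationship being retained because olefination of the unhindered aldehyde should outrun enolisation at low temperature.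

Step 15
Reactants: 24 (4R,5S)-4-ethenyl-5-(hydroxymethyl)-2,6,6-trimethylcyclohex-1-en-1-yl trifluoromethanesulfonate
Product: 26 (4R,5S)-4-ethenyl-2,6,6-trimethyl-5-(3-methylbut-3-en-1-yl)cyclohex-1-en-1-yl trifluoromethanesulfonate, via primary alkyl triflate 25 (not isolated)
Conditions: Tf2O, 2,6-lutidine, CH2Cl2, −78 °C; then (2-methylallyl)MgCl, CuBr·SMe2 (10 mol %), THF, −78 to −30 °C
Reagents that add atoms: (2-methylprop-2-en-1-yl)magnesium chloride, C=C(C)C[Mg]Cl
Why: Triflation and copper-catalysed sp3–sp3 Grignard cross-coupling: the primary alkyl triflate is displaced by the methallyl nucleophile far faster than the hindered tetrasubstituted enol triflate reacts, which completes the 3-methylbut-3-enyl arm.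

Step 16
Reactants: 13 methyl (2R)-2-[(3R,6S)-6-ethenyl-6-methyl-1,2-dioxan-3-yl]propanoate; 26 (4R,5S)-4-ethenyl-2,6,6-trimethyl-5-(3-methylbut-3-en-1-yl)cyclohex-1-en-1-yl trifluoromethanesulfonate
Product: 28 methyl (2R)-2-[(3R,6R)-6-{2-[(4R,5S)-4-ethenyl-2,6,6-trimethyl-5-(3-methylbut-3-en-1-yl)cyclohex-1-en-1-yl]ethyl}-6-methyl-1,2-dioxan-3-yl]propanoate, via B-alkyl-9-BBN 27 (not isolated)
Conditions: 13 (1.3 equiv), 9-BBN dimer, THF, 0 °C to rt; then 3 M aq. K3PO4, 26, Pd(dppf)Cl2·CH2Cl2 (8 mol %), AsPh3 (16 mol %), DMF, rt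
Reagents that add atoms: none
Why: Hydroboration and B-alkyl Suzuki–Miyaura coupling: 9-BBN adds to the terminal carbon of the vinyl group and the primary alkylborane is transferred to the enol triflate under palladium catalysis with mild aqueous base at room temperature, conditions that should spare the dialkyl peroxide, the ester and the two olefinic arms (excess borane is quenched by the aqueous base before 26 is added).

Step 17
Reactants: 28 methyl (2R)-2-[(3R,6R)-6-{2-[(4R,5S)-4-ethenyl-2,6,6-trimethyl-5-(3-methylbut-3-en-1-yl)cyclohex-1-en-1-yl]ethyl}-6-methyl-1,2-dioxan-3-yl]propanoate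
Product: 29 methyl (2R)-2-[(3R,6R)-6-methyl-6-{2-[(4aR,8aS)-1,1,3,6-tetramethyl-1,4,4a,7,8,8a-hexahydronaphthalen-2-yl]ethyl}-1,2-dioxan-3-yl]propanoate (target)
Conditions: second-generation Grubbs catalyst (H2IMes)(PCy3)Cl2Ru=CHPh (5 mol %), CH2Cl2 (5 mM), 40 °C
Reagents that add atoms: none
Why: Ring-closing olefin metathesis: the ruthenium alkylidene initiates at the monosubstituted vinyl group on C-4 of ring A, the new carbene engages the 1,1-disubstituted olefin of the C-5 arm through a ruthenacyclobutane, and cycloreversion releases ethene and the trisubstituted C5=C6 double bond. The closest known reaction type is ring-closing metathesis of a vinyl/isopropenyl diene to a 1-methylcyclohexene, a reaction that is expected to tolerate dialkyl peroxides. Ring B closes as a six-membered carbocycle by union of the two olefin termini, ring A acting as a two-carbon cis tether. No stereocentre is created; C-4a and C-8a are set in step 11 under control of the lactone template, are not epimerisable under the neutral conditions, and their cis arrangement places both arms on one face so that cyclisation should outrun oligomerisation at high dilution. The selectivity needed is chemoselectivity among three C=C bonds and tolerance of the O–O bond: the tetrasubstituted C2=C3 olefin is inert to the catalyst, the only monosubstituted olefin is the initiation site, and the peroxide and ester should not react with the ruthenium carbene. The position of the new double bond is dictated by the structure of diene 28, so no regioisomeric olefin can arise.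

**Compound list**

1 | 3-methylbut-3-en-2-ol (racemic) | CC(O)C(C)=C | starting material
2 | ethyl vinyl ether | C=COCC | starting material
3 | 3-(ethenyloxy)-2-methylbut-1-ene | C=COC(C)C(C)=C | intermediate (not isolated)
4 | (4E)-4-methylhex-4-enal | O=CCC/C(C)=C/C | intermediate
5 | (3S,4S,7E)-3,7-dimethylnona-1,7-dien-4-ol | C=C[C@H](C)[C@@H](O)CC/C(C)=C/C | intermediate
6 | (3S,4S,7E)-3,7-dimethylnona-1,7-dien-4-yl methanesulfonate | C=C[C@H](C)[C@@H](OS(C)(=O)=O)CC/C(C)=C/C | intermediate
7 | (3S,4S)-6-[(2R,3R)-2,3-dimethyloxiran-2-yl]-3-methylhex-1-en-4-yl methanesulfonate | C=C[C@H](C)[C@@H](OS(C)(=O)=O)CC[C@]1(C)[C@@H](C)O1 | intermediate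
8 | (3S,4S,7S,8R)-7-hydroperoxy-8-hydroxy-3,7-dimethylnon-1-en-4-yl methanesulfonate | C=C[C@H](C)[C@@H](OS(C)(=O)=O)CC[C@](C)(OO)[C@@H](C)O | intermediate
9 | (1R)-1-[(3S,6R)-6-[(2S)-but-3-en-2-yl]-3-methyl-1,2-dioxan-3-yl]ethan-1-ol | C=C[C@H](C)[C@H]1CC[C@@](C)([C@@H](C)O)OO1 | intermediate
10 | (2R)-2-[(3R,6S)-6-[(1R)-1-hydroxyethyl]-6-methyl-1,2-dioxan-3-yl]propanal | O=C[C@H](C)[C@H]1CC[C@@](C)([C@@H](C)O)OO1 | intermediate (not isolated)
11 | (2R)-2-[(3R,6S)-6-[(1R)-1-hydroxyethyl]-6-methyl-1,2-dioxan-3-yl]propanoic acid | OC(=O)[C@H](C)[C@H]1CC[C@@](C)([C@@H](C)O)OO1 | intermediate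
12 | methyl (2R)-2-[(3R,6S)-6-[(1R)-1-hydroxyethyl]-6-methyl-1,2-dioxan-3-yl]propanoate | COC(=O)[C@H](C)[C@H]1CC[C@@](C)([C@@H](C)O)OO1 | intermediate
13 | methyl (2R)-2-[(3R,6S)-6-ethenyl-6-methyl-1,2-dioxan-3-yl]propanoate (fragment 1) | COC(=O)[C@H](C)[C@H]1CC[C@@](C)(C=C)OO1 | intermediate
14 | 2-methylpentan-3-one | CCC(=O)C(C)C | starting material
15 | 2,4-dimethylpent-1-en-3-one | C=C(C)C(=O)C(C)C | intermediate
16 | (5R)-5-{[(1R,2S,5R)-5-methyl-2-(propan-2-yl)cyclohexyl]oxy}furan-2(5H)-one | O=C1C=C[C@H](O[C@@H]2C[C@H](C)CC[C@H]2C(C)C)O1 | starting material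
17 | lithium 2,4-dimethylpenta-1,3-dien-3-olate | [Li+].[O-]C(=C(C)C)C(C)=C | intermediate (not isolated)
18 | lithium enolate of the 4-(2,4-dimethyl-3-oxopent-4-en-2-yl)-5-menthyloxy-dihydrofuranone Michael adduct (new C–C bond trans to the menthyloxy group) | C=C(C)C(=O)C(C)(C)[C@@H]1C=C([O-])O[C@H]1O[C@@H]2C[C@H](C)CC[C@H]2C(C)C.[Li+] | intermediate (not isolated)
19 | lithium (3R,3aS,7aS)-4,4,6-trimethyl-3-menthyloxy-1-oxo-1,3,3a,4,7,7a-hexahydro-2-benzofuran-5-olate (cis-fused) | [Li+].[O-]C1=C(C)C[C@@H]2C(=O)O[C@@H](O[C@@H]3C[C@H](C)CC[C@H]3C(C)C)[C@@H]2C1(C)C | intermediate (not isolated)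
20 | (3R,3aS,7aS)-4,4,6-trimethyl-3-{[(1R,2S,5R)-5-methyl-2-(propan-2-yl)cyclohexyl]oxy}-1-oxo-1,3,3a,4,7,7a-hexahydro-2-benzofuran-5-yl trifluoromethanesulfonate | FC(F)(F)S(=O)(=O)OC1=C(C)C[C@@H]2C(=O)O[C@@H](O[C@@H]3C[C@H](C)CC[C@H]3C(C)C)[C@@H]2C1(C)C | intermediate
21 | (3aS,7aS)-3-hydroxy-4,4,6-trimethyl-1-oxo-1,3,3a,4,7,7a-hexahydro-2-benzofuran-5-yl trifluoromethanesulfonate (pseudo-acid, anomeric mixture) | FC(F)(F)S(=O)(=O)OC1=C(C)C[C@@H]2C(=O)OC(O)[C@@H]2C1(C)C | intermediate (not isolated)
22 | (3aS,7aS)-4,4,6-trimethyl-1-oxo-1,3,3a,4,7,7a-hexahydro-2-benzofuran-5-yl trifluoromethanesulfonate | FC(F)(F)S(=O)(=O)OC1=C(C)C[C@@H]2C(=O)OC[C@@H]2C1(C)C | intermediate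
23 | (3aS,7aS)-1-hydroxy-4,4,6-trimethyl-1,3,3a,4,7,7a-hexahydro-2-benzofuran-5-yl trifluoromethanesulfonate (anomeric mixture) | FC(F)(F)S(=O)(=O)OC1=C(C)C[C@@H]2C(O)OC[C@@H]2C1(C)C | intermediate
24 | (4R,5S)-4-ethenyl-5-(hydroxymethyl)-2,6,6-trimethylcyclohex-1-en-1-yl trifluoromethanesulfonate | FC(F)(F)S(=O)(=O)OC1=C(C)C[C@H](C=C)[C@H](CO)C1(C)C | intermediate
25 | [(1S,6R)-6-ethenyl-2,2,4-trimethyl-3-(trifluoromethanesulfonyloxy)cyclohex-3-en-1-yl]methyl trifluoromethanesulfonate | FC(F)(F)S(=O)(=O)OC1=C(C)C[C@H](C=C)[C@H](COS(=O)(=O)C(F)(F)F)C1(C)C | intermediate (not isolated)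
26 | (4R,5S)-4-ethenyl-2,6,6-trimethyl-5-(3-methylbut-3-en-1-yl)cyclohex-1-en-1-yl trifluoromethanesulfonate (fragment 2) | FC(F)(F)S(=O)(=O)OC1=C(C)C[C@H](C=C)[C@H](CCC(C)=C)C1(C)C | intermediate
27 | methyl (2R)-2-[(3R,6R)-6-[2-(9-borabicyclo[3.3.1]nonan-9-yl)ethyl]-6-methyl-1,2-dioxan-3-yl]propanoate | COC(=O)[C@H](C)[C@H]1CC[C@@](C)(CCB2C3CCCC2CCC3)OO1 | intermediate (not isolated)
28 | methyl (2R)-2-[(3R,6R)-6-{2-[(4R,5S)-4-ethenyl-2,6,6-trimethyl-5-(3-methylbut-3-en-1-yl)cyclohex-1-en-1-yl]ethyl}-6-methyl-1,2-dioxan-3-yl]propanoate | COC(=O)[C@H](C)[C@H]1CC[C@@](C)(CCC2=C(C)C[C@H](C=C)[C@H](CCC(C)=C)C2(C)C)OO1 | intermediate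
29 | methyl (2R)-2-[(3R,6R)-6-methyl-6-{2-[(4aR,8aS)-1,1,3,6-tetramethyl-1,4,4a,7,8,8a-hexahydronaphthalen-2-yl]ethyl}-1,2-dioxan-3-yl]propanoate | COC(=O)[C@H](C)[C@H]1CC[C@@](C)(CCC2=C(C)C[C@@H]3C=C(C)CC[C@@H]3C2(C)C)OO1 | target

**Count**

Total: 17 steps. Longest linear sequence: 11 steps (steps 1–9, 16, 17). The ring A branch (steps 10–15) is 6 steps before the union.

**Steps most likely to fail, with fallbacks**

1. Step 11 (double Michael annulation and triflation). What may go wrong: deprotonation at the vinylic methyl instead of the isopropyl methine; conjugate addition of the amide or the dienolate to unreacted enone (oligomerisation); incomplete or non-cis ring-closing Michael addition. The fallback sets out from 15 and 16 and comes back to the route at 19. Ketone 15 is enolised under soft conditions (t-BuMe2SiOTf, Et3N, CH2Cl2, 0 °C) to the silyl dienol ether 3-(tert-butyldimethylsilyloxy)-2,4-dimethylpenta-1,3-diene F1. F1 and 16 are combined under silyl triflimide catalysis (t-BuMe2SiNTf2, CH2Cl2, −78 °C). This is a Lewis-acid stepwise [4+2]: Mukaiyama–Michael addition anti to the menthyloxy group, then intramolecular Mukaiyama–Michael closure. It should give the cis-fused bicyclic silyl enol ether F2 without any strong base. MeLi (THF, 0 °C) then cleaves the silyl enol ether to lithium enolate 19, which is triflated as in step 11 to give 20.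

2. Step 16 (hydroboration and B-alkyl Suzuki coupling). What may go wrong: reductive cleavage of the O–O bond by the borane or by zerovalent palladium; base-induced retro-oxa-Michael opening and epimerisation of the β-peroxy ester; slow transmetalation at the hindered tetrasubstituted enol triflate. The fallback sets out from 26 and 13 and comes back to the route at 29; the fragments are joined by Wittig olefination and the extra olefin is reduced after ring closure.
   - 26 is methoxycarbonylated (Pd(OAc)2, 1,3-bis(diphenylphosphino)propane, CO, MeOH, Et3N, DMF, 60 °C; no peroxide is present at this stage) to the methyl ester F3.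
   - F3 is reduced (i-Bu2AlH, CH2Cl2, −78 °C) to the allylic alcohol F4, converted (CBr4, PPh3, CH2Cl2, 0 °C) to the allylic bromide F5 and quaternised (PPh3, MeCN, rt) to the phosphonium bromide F6.
   - 13 is ozonised (O3, CH2Cl2, −78 °C; Me2S) to the α-peroxy aldehyde F7.
   - F6 is deprotonated (NaHMDS, THF, −78 °C) to the ylide F8, which condenses with F7 to the diene F9 (olefin geometry immaterial).
   - Ring-closing metathesis of F9 under the conditions of step 17 gives F10. Diimide (KO2CN=NCO2K, AcOH, MeOH, 0 °C) then saturates only the disubstituted side-chain olefin, leaving the tri- and tetrasubstituted ring olefins and the peroxide, to give 29.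

3. Step 5 (perhydrolysis of the epoxide). What may go wrong: partial ionisation at the tertiary carbon with erosion of configuration, or acid-induced rearrangement of the epoxide to a carbonyl compound. The fallback sets out from 7 and comes back to the route at 9, bypassing 8. The secondary C–OO bond is made first and the ring is closed at the tertiary centre intramolecularly. The mesylate of 7 is displaced with inversion by the caesium salt of 2-methoxypropan-2-yl hydroperoxide (CsOH·H2O, DMF, rt) to give the peroxyketal F11. AcOH/H2O/THF unmasks the secondary hydroperoxide F12. A catalytic amount of camphorsulfonic acid (CH2Cl2, 0 °C) then induces 6-exo opening of the epoxide at the tertiary carbon by the tethered hydroperoxide with inversion, giving 9.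

**Further compounds**

F1 | step 11 | 3-(tert-butyldimethylsilyloxy)-2,4-dimethylpenta-1,3-diene | C=C(C)C(O[Si](C)(C)C(C)(C)C)=C(C)C
F2 | step 11 | (3R,3aS,7aS)-5-(tert-butyldimethylsilyloxy)-4,4,6-trimethyl-3-{[(1R,2S,5R)-5-methyl-2-(propan-2-yl)cyclohexyl]oxy}-3a,4,7,7a-tetrahydro-2-benzofuran-1(3H)-one | CC(C)(C)[Si](C)(C)OC1=C(C)C[C@@H]2C(=O)O[C@@H](O[C@@H]3C[C@H](C)CC[C@H]3C(C)C)[C@@H]2C1(C)C
F3 | step 16 | methyl (4R,5S)-4-ethenyl-2,6,6-trimethyl-5-(3-methylbut-3-en-1-yl)cyclohex-1-ene-1-carboxylate | COC(=O)C1=C(C)C[C@H](C=C)[C@H](CCC(C)=C)C1(C)C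
F4 | step 16 | [(4R,5S)-4-ethenyl-2,6,6-trimethyl-5-(3-methylbut-3-en-1-yl)cyclohex-1-en-1-yl]methanol | OCC1=C(C)C[C@H](C=C)[C@H](CCC(C)=C)C1(C)C
F5 | step 16 | (4R,5S)-1-(bromomethyl)-4-ethenyl-2,6,6-trimethyl-5-(3-methylbut-3-en-1-yl)cyclohex-1-ene | BrCC1=C(C)C[C@H](C=C)[C@H](CCC(C)=C)C1(C)C
F6 | step 16 | {[(4R,5S)-4-ethenyl-2,6,6-trimethyl-5-(3-methylbut-3-en-1-yl)cyclohex-1-en-1-yl]methyl}triphenylphosphonium bromide | [Br-].c1ccccc1[P+](c1ccccc1)(c1ccccc1)CC1=C(C)C[C@H](C=C)[C@H](CCC(C)=C)C1(C)C
F7 | step 16 | methyl (2R)-2-[(3R,6S)-6-formyl-6-methyl-1,2-dioxan-3-yl]propanoate | COC(=O)[C@H](C)[C@H]1CC[C@@](C)(C=O)OO1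
F8 | step 16 | {[(4R,5S)-4-ethenyl-2,6,6-trimethyl-5-(3-methylbut-3-en-1-yl)cyclohex-1-en-1-yl]methylidene}triphenylphosphorane | c1ccccc1P(c1ccccc1)(c1ccccc1)=CC1=C(C)C[C@H](C=C)[C@H](CCC(C)=C)C1(C)C
F9 | step 16 | methyl (2R)-2-[(3R,6S)-6-{2-[(4R,5S)-4-ethenyl-2,6,6-trimethyl-5-(3-methylbut-3-en-1-yl)cyclohex-1-en-1-yl]ethenyl}-6-methyl-1,2-dioxan-3-yl]propanoate | COC(=O)[C@H](C)[C@H]1CC[C@@](C)(C=CC2=C(C)C[C@H](C=C)[C@H](CCC(C)=C)C2(C)C)OO1
F10 | step 16 | methyl (2R)-2-[(3R,6S)-6-methyl-6-{2-[(4aR,8aS)-1,1,3,6-tetramethyl-1,4,4a,7,8,8a-hexahydronaphthalen-2-yl]ethenyl}-1,2-dioxan-3-yl]propanoate | COC(=O)[C@H](C)[C@H]1CC[C@@](C)(C=CC2=C(C)C[C@@H]3C=C(C)CC[C@@H]3C2(C)C)OO1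
F11 | step 5 | (2R,3R)-2-[(3R,4S)-3-[(2-methoxypropan-2-yl)peroxy]-4-methylhex-5-en-1-yl]-2,3-dimethyloxirane | C=C[C@H](C)[C@H](OOC(C)(C)OC)CC[C@]1(C)[C@@H](C)O1
F12 | step 5 | (2R,3R)-2-[(3R,4S)-3-hydroperoxy-4-methylhex-5-en-1-yl]-2,3-dimethyloxirane | C=C[C@H](C)[C@H](OO)CC[C@]1(C)[C@@H](C)O1
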